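**Plan**

Numbering used throughout (seco-aromadendrane style): carbocycle C1, C5 (ring-fusion CH), C6, C7 (cyclopropane CH), C8, C9, C10 (C(OH)Me); C11 = quaternary cyclopropane carbon bearing C12 (CH2OAc) and C13 (CH2O); pyran C2 (acetal), C3=C4; C15 = CH2 between C4 and the ether oxygen; C14 = methyl.
Cuts (retro): acetates and silyl ether; O–C2 and the C2 oxidation level (lactol ← enol lactone ← formyl acid); C15–O and C4–C15 of the oxepane (oxa-Michael, Mannich with CH2O); C3–C4 (Wittig); C6–C11 and C7–C11 (malonate carbene); then C6=C7 and C10–OH are re-joined as an oxygen bridge and C8 is excised, which gives a 7-oxanorbornanone and so 2-methylfuran + maleic anhydride.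
Enabling feature: in the seven-membered carbocycle C10 (C–O, Me) and C6 stand 1,4 and flank the cis pair C1/C5, whose carbon substituents are cis to the C10 oxygen; this is the exo furan–maleic anhydride adduct with one ring carbon (C8) missing, and a C7 ketone next to the oxygen-bearing bridgehead C6 lets CH2 be inserted between C7 and C9 only.
Forward ring order: oxanorbornene (Diels–Alder) → six-membered carbocycle enlarged to the seven-membered one → zinc opens the oxygen bridge (C6=C7, C10–O held as a bridged lactone) → cyclopropane → oxepane → enol lactone → acetoxy-dihydropyran.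
Stereochemistry: C1, C5, C10 (relative) from the exo Diels–Alder adduct, absolute from alkaloid-catalysed methanolysis (parallel kinetic resolution); C6, C7 from carbene addition anti to the C5 side chain; C11 from ring closure by the endo CH2OH only; C2 from equilibrating lactol acetylation.

Key step: step 6

Assumption: the quinine-derived catalyst is taken to open the drawn enantiomer of 3 at the carbonyl remote from the bridgehead methyl; should the sense be opposite, the quinidine-derived pseudo-enantiomer (DHQD)2AQN is used with no other change.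

**Route**

Step 1
Reactants: 1 2-methylfuran; 2 maleic anhydride
Product: 3 racemic exo Diels–Alder adduct (1-methyl-7-oxabicyclo[2.2.1]hept-5-ene-2,3-exo-dicarboxylic anhydride)
Conditions: Et2O, rt, 24 h; crystallisation
Reagents that add atoms: none
Why: Diels–Alder cycloaddition of an electron-rich furan to maleic anhydride is reversible at room temperature, so the thermodynamic exo adduct should crystallise, the cis dienophile fixing H-1/H-5 cis and the exo mode placing both carbonyl carbons (future C2, C4) on the side of the oxygen bridge (future C10–OH).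

Step 2
Reactants: 3 racemic exo adduct
Product: 4 hemiester (CO2Me on C5, CO2H on C1; single enantiomer)
Conditions: (DHQ)2AQN (15 mol %), MeOH (10 equiv), Et2O, −20 °C; chromatographic removal of the regioisomeric hemiester
Reagents that add atoms: methanol, CO
Why: Cinchona-alkaloid-catalysed alcoholysis of a cyclic anhydride run as a parallel kinetic resolution, in which the catalyst should open each enantiomer at the carbonyl of the same prochirality (in the drawn enantiomer the unhindered one remote from the bridgehead methyl), so that 4 and the hemiester of the mirror-image skeleton are constitutional isomers and can be separated, fixing the absolute configuration of C1, C5 and C10.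

Step 3
Reactants: 4 hemiester
Product: 5 mixed diester (tert-butyl ester on C1, methyl ester on C5)
Conditions: t-BuOC(=NH)CCl3 (2 equiv), CH2Cl2/cyclohexane, rt
Reagents that add atoms: tert-butyl 2,2,2-trichloroacetimidate, CC(C)(C)OC(=N)C(Cl)(Cl)Cl
Why: Acid-catalysed O-tert-butylation of the carboxylic acid by the trichloroacetimidate (imidate esterification) gives an ester at C2 that should survive the later hydride and ylide steps in which the C4 methyl ester reacts.

Step 4
Reactants: 5 mixed diester
Product: 6 exo alcohol (OH on C7)
Conditions: 9-BBN (1.5 equiv), THF, 0 °C → rt; then 30% H2O2, 3 M aq. NaOAc, 0 °C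
Reagents that add atoms: hydrogen peroxide, OO
Why: Hydroboration–oxidation, in which the bulky borane should add syn from the exo face and place boron on the alkene carbon (C7) remote from the methyl-substituted bridgehead, oxidation with retention giving the exo alcohol (a centre that is removed later).

Step 5
Reactants: 6 exo alcohol
Product: 7 7-oxanorbornan-2-one (ketone at C7)
Conditions: Dess–Martin periodinane, CH2Cl2, rt
Reagents that add atoms: none
Why: Dess–Martin oxidation under base-free conditions gives the ketone without the β-elimination of the bridge oxygen that an enolate at C9 would cause.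

Step 6
Reactants: 7 7-oxanorbornan-2-one
Product: 9 8-oxabicyclo[3.2.1]octan-2-one (seven-membered carbocycle, C8 inserted), via α-silyl ketone 8 (not isolated)
Conditions: Me3SiCHN2 (1.5 equiv), Sc(OTf)3 (10 mol %), CH2Cl2, −78 → 0 °C; then 1 M HCl, THF, rt
Reagents that add atoms: (trimethylsilyl)diazomethane, C[Si](C)(C)C=[N+]=[N-]
Why: The Lewis-acid-bound ketone is attacked at C7 by the nucleophilic carbon of Me3SiCHN2 from the open exo face to give a β-oxido diazonium, and the antiperiplanar C7–C9 bond migrates with loss of N2, so the six-membered carbocycle C1–C5–C6–C7–C9–C10 becomes seven-membered with the new carbon (C8) between C7 and C9; the α-silyl ketone 8 is protodesilylated on acidic work-up. The closest known reaction type is the Tiffeneau–Demjanov/diazoalkane one-carbon enlargement of 7-oxanorbornan-2-ones to 8-oxabicyclo[3.2.1]octan-2-ones. No ring is closed here: an existing ring is enlarged by insertion, and the oxygen bridge stays as a tether that holds C6 and C10 until step 9. No stereocentre of the target is made (the silylated carbon of 8 is lost), and C1, C5, C6 and C10 are untouched because nothing is enolised under these base-free conditions. The step needs migration of the methylene C9 and not of the bridgehead C6, which is secured by the inductively withdrawing bridge oxygen on C6 and by the strain of shifting a bridgehead bond; it also needs chemoselectivity for the ketone over the two esters, which the far more electrophilic Lewis-acid-bound ketone provides.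

Step 7
Reactants: 9 ring-enlarged ketone
Product: 10 alcohol (OH on C7)
Conditions: NaBH4, MeOH, −20 °C
Reagents that add atoms: none
Why: Borohydride reduction of the ketone, far more reactive than either ester, should occur from the face remote from the two-carbon bridge to give the equatorial alcohol, whose configuration is irrelevant because C7 becomes sp2 in step 9.

Step 8
Reactants: 10 alcohol
Product: 11 iodide (I on C7)
Conditions: I2, PPh3, imidazole, toluene, 70 °C
Reagents that add atoms: iodine, II
Why: Appel-type iodination converts the secondary alcohol into the iodide with inversion by SN2 displacement of the oxyphosphonium group.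

Step 9
Reactants: 11 iodide
Product: 13 bridged γ-lactone (C10–O–C4=O; C6=C7 alkene), via hydroxy diester 12 (not isolated)
Conditions: Zn dust (10 equiv), THF/EtOH, 60 °C; then PPTS (cat.), toluene, 60 °C
Reagents that add atoms: none
Why: Boord-type zinc-mediated reductive β-elimination, in which zinc inserts into the C7–I bond and the organozinc expels the β-oxygen at C6, opens the bridge regiospecifically to the C6=C7 alkene and the C10 tertiary alkoxide, which is held cis-1,3 to the C4 methyl ester by the Diels–Alder geometry and lactonises, masking the tertiary alcohol and telling C4 from C2.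

Step 10
Reactants: 13 bridged γ-lactone
Product: 14 lactol (anomers)
Conditions: i-Bu2AlH (1.1 equiv), CH2Cl2, −78 °C
Reagents that add atoms: none
Why: Partial reduction of a lactone to the lactol with i-Bu2AlH at −78 °C, where the tetrahedral aluminate is stable and the hindered tert-butyl ester is not attacked.

Step 11
Reactants: 14 lactol
Product: 16 silyl-protected enol ether (C5–CH=CH–OMe, C10–OSiEt3), via hydroxy enol ether 15 (not isolated)
Conditions: Ph3P(Cl)CH2OMe (3 equiv), KN(SiMe3)2 (3.5 equiv), THF, 0 °C; then Et3SiOTf (2 equiv), −78 → 0 °C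
Reagents that add atoms: (methoxymethyl)triphenylphosphonium chloride, COC[P+](c1ccccc1)(c1ccccc1)c1ccccc1.[Cl-]; triethylsilyl trifluoromethanesulfonate, CC[Si](CC)(CC)OS(=O)(=O)C(F)(F)F
Why: Wittig methoxymethylenation of the lactol through its open hydroxy-aldehyde form adds C3 as an enol ether, and the tertiary alkoxide released is O-silylated in the same flask, protecting C10–OH for the rest of the route.

Step 12
Reactants: 16 silyl-protected enol ether
Product: 17 dimethyl acetal
Conditions: MeOH, PPTS (cat.), rt
Reagents that add atoms: methanol, CO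
Why: Acid-catalysed addition of methanol to the enol ether (acetalisation) removes the electron-rich alkene, so that the electrophilic carbene of step 13 can only meet the ring alkene.

Step 13
Reactants: 17 dimethyl acetal
Product: 18 cyclopropane diester
Conditions: dimethyl diazomalonate (2 equiv, slow addition), Rh2(esp)2 (1 mol %), CH2Cl2, rt
Reagents that add atoms: dimethyl diazomalonate, COC(=O)C(=[N+]=[N-])C(=O)OC
Why: Dirhodium-carboxylate-catalysed cyclopropanation by the acceptor/acceptor carbene, which should add to the cis ring alkene from the face opposite to the acetal side chain on the adjacent C5, setting C6 and C7 with the cyclopropane cis to H-5 as in the target.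

Step 14
Reactants: 18 cyclopropane diester
Product: 19 diol
Conditions: LiBH4 (4 equiv), THF/MeOH, 0 °C → rt
Reagents that add atoms: none
Why: Chemoselective borohydride reduction, in which LiBH4 reduces the two activated methyl esters of the malonate to the 1,3-diol and leaves the hindered tert-butyl ester, the acetal and the silyl ether.

Step 15
Reactants: 19 diol
Product: 22 oxepane aldehyde (C13–O–C15 closed; CHO on C4, epimers), via aldehyde 20 (not isolated), via enal 21 (not isolated)
Conditions: PPTS, acetone/H2O, 45 °C; then 37% aq. CH2O, pyrrolidine (20 mol %), EtCO2H (20 mol %), i-PrOH, 45 °C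
Reagents that add atoms: water, O; formaldehyde, C=O
Why: Mild acetal hydrolysis followed by amine/acid-catalysed Mannich condensation–elimination (α-methylenation) introduces C15 as a 2-substituted acrolein, which the endo hydroxymethyl group (the only one that reaches the β-carbon) closes by a 7-endo-trig oxa-Michael addition under iminium activation, a ring closure that differentiates the two CH2OH groups and so fixes C11, while the new C4 centre is inconsequential because it becomes sp2 in step 16.

Step 16
Reactants: 22 oxepane aldehyde
Product: 24 enol lactone acetate (C2 lactone carbonyl, C3=C4, C12–OAc), via formyl acid 23 (not isolated)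
Conditions: Me3SiOTf (4 equiv), 2,6-lutidine (6 equiv), CH2Cl2, 0 °C; aqueous work-up; then Ac2O, NaOAc (cat.), 90 °C
Reagents that add atoms: acetic anhydride, CC(=O)OC(C)=O
Why: Silyl-triflate cleavage of the tert-butyl ester (silyl ester, loss of isobutene) leaves the tertiary silyl ether intact, and the resulting formyl acid is cyclodehydrated through the mixed anhydride and O-acylation of the aldehyde enol (enol lactonisation), which places the double bond at C3=C4 unambiguously because C4 is the only enolisable position of the aldehyde, the primary alcohol being acetylated on the way.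

Step 17
Reactants: 24 enol lactone acetate
Product: 25 lactol diol (C2–OH anomers, C12–OH)
Conditions: i-Bu2AlH (3.5 equiv), CH2Cl2, −78 °C
Reagents that add atoms: none
Why: Partial i-Bu2AlH reduction of an enol lactone to the lactol, the aluminate being stable at −78 °C (the known conversion of iridoid enol lactones into their lactols), with the acetate cleaved by the excess hydride.

Step 18
Reactants: 25 lactol diol
Product: 26 silyl-protected diacetate
Conditions: Ac2O, pyridine, DMAP (cat.), CH2Cl2, 0 °C
Reagents that add atoms: acetic anhydride, CC(=O)OC(C)=O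
Why: Acetylation of the primary alcohol and of the lactol, whose anomers interconvert by ring opening under the basic conditions, so that the acetate should settle pseudo-axial on the convex face, trans to the C1–C10 bond and cis to H-1, which is the C2 configuration of the target.

Step 19
Reactants: 26 silyl-protected diacetate
Product: 27 target CNP0250836.3
Conditions: Bu4NF/AcOH (1:1), THF, 0 °C → rt
Reagents that add atoms: none
Why: Fluoride-induced cleavage of the tertiary triethylsilyl ether, buffered with acetic acid so that neither acetate is touched and the freed C10–OH does not add to the enol ether under acid catalysis.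

**Compound list**

1 | 2-methylfuran | Cc1ccco1 | starting material
2 | maleic anhydride | O=C1OC(=O)C=C1 | starting material
3 | exo-1-methyl-7-oxabicyclo[2.2.1]hept-5-ene-2,3-dicarboxylic anhydride (racemate; SMILES shows the enantiomer carried on) | [C@@H]12C(=O)OC(=O)[C@@H]1[C@H]3C=C[C@]2(C)O3 | intermediate
4 | 3-exo-(methoxycarbonyl)-1-methyl-7-oxabicyclo[2.2.1]hept-5-ene-2-exo-carboxylic acid (acid next to the methyl-bearing bridgehead) | OC(=O)[C@@H]1[C@H](C(=O)OC)[C@H]2C=C[C@]1(C)O2 | intermediate
5 | 2-tert-butyl 3-methyl 1-methyl-7-oxabicyclo[2.2.1]hept-5-ene-2-exo,3-exo-dicarboxylate | CC(C)(C)OC(=O)[C@@H]1[C@H](C(=O)OC)[C@H]2C=C[C@]1(C)O2 | intermediate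
6 | 2-tert-butyl 3-methyl 5-exo-hydroxy-1-methyl-7-oxabicyclo[2.2.1]heptane-2-exo,3-exo-dicarboxylate | CC(C)(C)OC(=O)[C@@H]1[C@H](C(=O)OC)[C@H]2[C@H](O)C[C@]1(C)O2 | intermediate
7 | 2-tert-butyl 3-methyl 1-methyl-5-oxo-7-oxabicyclo[2.2.1]heptane-2-exo,3-exo-dicarboxylate | CC(C)(C)OC(=O)[C@@H]1[C@H](C(=O)OC)[C@H]2C(=O)C[C@]1(C)O2 | intermediate
8 | 6-tert-butyl 7-methyl 5-methyl-2-oxo-3-(trimethylsilyl)-8-oxabicyclo[3.2.1]octane-6-exo,7-exo-dicarboxylate (silyl epimers) | CC(C)(C)OC(=O)[C@@H]1[C@H](C(=O)OC)[C@H]2C(=O)C([Si](C)(C)C)C[C@]1(C)O2 | intermediate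
9 | 6-tert-butyl 7-methyl 5-methyl-2-oxo-8-oxabicyclo[3.2.1]octane-6-exo,7-exo-dicarboxylate | CC(C)(C)OC(=O)[C@@H]1[C@H](C(=O)OC)[C@H]2C(=O)CC[C@]1(C)O2 | intermediate
10 | 6-tert-butyl 7-methyl 2-hydroxy-5-methyl-8-oxabicyclo[3.2.1]octane-6-exo,7-exo-dicarboxylate (equatorial OH, on the face away from the oxygen bridge) | CC(C)(C)OC(=O)[C@@H]1[C@H](C(=O)OC)[C@H]2[C@@H](O)CC[C@]1(C)O2 | intermediate
11 | 6-tert-butyl 7-methyl 2-iodo-5-methyl-8-oxabicyclo[3.2.1]octane-6-exo,7-exo-dicarboxylate (iodide inverted, axial) | CC(C)(C)OC(=O)[C@@H]1[C@H](C(=O)OC)[C@H]2[C@H](I)CC[C@]1(C)O2 | intermediate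
12 | 1-tert-butyl 2-methyl 7-hydroxy-7-methylcyclohept-3-ene-1,2-dicarboxylate (both esters and OH all cis) | CC(C)(C)OC(=O)[C@@H]1[C@H](C(=O)OC)C=CCC[C@]1(C)O | intermediate
13 | tert-butyl 6-methyl-8-oxo-7-oxabicyclo[4.2.1]non-2-ene-9-carboxylate (ester syn to the lactone bridge) | CC(C)(C)OC(=O)[C@@H]1[C@H]2C=CCC[C@]1(C)OC2=O | intermediate
14 | tert-butyl 8-hydroxy-6-methyl-7-oxabicyclo[4.2.1]non-2-ene-9-carboxylate (lactol, anomers) | CC(C)(C)OC(=O)[C@@H]1[C@H]2C=CCC[C@]1(C)OC2O | intermediate
15 | tert-butyl 7-hydroxy-2-(2-methoxyethenyl)-7-methylcyclohept-3-ene-1-carboxylate (E/Z; ring substituents all cis) | CC(C)(C)OC(=O)[C@@H]1[C@H](C=COC)C=CCC[C@]1(C)O | intermediate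
16 | tert-butyl 2-(2-methoxyethenyl)-7-methyl-7-(triethylsilyloxy)cyclohept-3-ene-1-carboxylate (E/Z; ring substituents all cis) | CC(C)(C)OC(=O)[C@@H]1[C@H](C=COC)C=CCC[C@]1(C)O[Si](CC)(CC)CC | intermediate
17 | tert-butyl 2-(2,2-dimethoxyethyl)-7-methyl-7-(triethylsilyloxy)cyclohept-3-ene-1-carboxylate | CC(C)(C)OC(=O)[C@@H]1[C@H](CC(OC)OC)C=CCC[C@]1(C)O[Si](CC)(CC)CC | intermediate
18 | 3-tert-butyl 8,8-dimethyl 2-(2,2-dimethoxyethyl)-4-methyl-4-(triethylsilyloxy)bicyclo[5.1.0]octane-3,8,8-tricarboxylate (cyclopropane trans to the C2 side chain) | CC(C)(C)OC(=O)[C@@H]1[C@H](CC(OC)OC)[C@@H]2[C@@H](C2(C(=O)OC)C(=O)OC)CC[C@]1(C)O[Si](CC)(CC)CC | intermediate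
19 | tert-butyl 2-(2,2-dimethoxyethyl)-8,8-bis(hydroxymethyl)-4-methyl-4-(triethylsilyloxy)bicyclo[5.1.0]octane-3-carboxylate | CC(C)(C)OC(=O)[C@@H]1[C@H](CC(OC)OC)[C@@H]2[C@@H](C2(CO)CO)CC[C@]1(C)O[Si](CC)(CC)CC | intermediate
20 | tert-butyl 8,8-bis(hydroxymethyl)-4-methyl-2-(2-oxoethyl)-4-(triethylsilyloxy)bicyclo[5.1.0]octane-3-carboxylate | CC(C)(C)OC(=O)[C@@H]1[C@H](CC=O)[C@@H]2[C@@H](C2(CO)CO)CC[C@]1(C)O[Si](CC)(CC)CC | intermediate
21 | tert-butyl 8,8-bis(hydroxymethyl)-4-methyl-2-(3-oxoprop-1-en-2-yl)-4-(triethylsilyloxy)bicyclo[5.1.0]octane-3-carboxylate | CC(C)(C)OC(=O)[C@@H]1[C@H](C(=C)C=O)[C@@H]2[C@@H](C2(CO)CO)CC[C@]1(C)O[Si](CC)(CC)CC | intermediate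
22 | tricyclic oxepane aldehyde: C13–O–C15 ring closed, CHO (C3) on C4 (epimers), exo CH2OH (C12), C10–OSiEt3, tert-butyl ester at C2 | OC[C@@]12COCC(C=O)[C@@H]3[C@@H]1[C@@H]2CC[C@](C)(O[Si](CC)(CC)CC)[C@@H]3C(=O)OC(C)(C)C | intermediate
23 | formyl acid: carboxylic acid (C2) corresponding to 22 | OC[C@@]12COCC(C=O)[C@@H]3[C@@H]1[C@@H]2CC[C@](C)(O[Si](CC)(CC)CC)[C@@H]3C(O)=O | intermediate
24 | enol lactone: C2 lactone carbonyl, O–C3=C4, C12–OAc, C10–OSiEt3 | CC(=O)OC[C@@]12COCC3=COC(=O)[C@@H]4[C@H]3[C@@H]1[C@@H]2CC[C@]4(C)O[Si](CC)(CC)CC | intermediate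
25 | lactol diol: C2–OH (anomers), C12–OH, C10–OSiEt3 | OC[C@@]12COCC3=COC(O)[C@@H]4[C@H]3[C@@H]1[C@@H]2CC[C@]4(C)O[Si](CC)(CC)CC | intermediate
26 | 10-O-triethylsilyl ether of the target | CC(=O)OC[C@@]12COCC3=CO[C@H](OC(C)=O)[C@@H]4[C@H]3[C@@H]1[C@@H]2CC[C@]4(C)O[Si](CC)(CC)CC | intermediate
27 | CNP0250836.3 | CC(=O)OC[C@@]12COCC3=CO[C@H](OC(C)=O)[C@@H]4[C@H]3[C@@H]1[C@@H]2CC[C@]4(C)O | target

**Count and risks**

Total steps: 19. Longest linear sequence: 19 (the route is fully linear from 1 and 2).

Steps most likely to fail:

Step 2 – insufficient discrimination between the two enantiomers, or between the two carbonyl groups, in the catalysed methanolysis. Fallback: from 3, uncatalysed methanolysis (MeOH, Et3N cat., Et2O, 0 °C; the unhindered carbonyl reacts) gives 4 together with its mirror image F1 as the racemate. Classical resolution by crystallising the 1-phenylethylammonium salt F2 (made with the appropriate enantiomer of the amine) from EtOAc, then acidification with 1 M HCl, returns enantiopure 4, where the route is rejoined.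

Step 13 – slow carbene transfer to the hindered cis ring alkene (carbene dimerisation, C–H insertion) or erosion of facial selectivity. Fallback: from 17, dibromocarbene (CHBr3, 50% aq. NaOH, BnEt3NCl), a smaller and more reactive carbene, gives the dibromocyclopropane F3. Bromine–lithium exchange (n-BuLi, THF, −100 °C) and trapping with ClCO2Me gives the bromo ester F4, and a second exchange and carboxylation gives the malonate 18, where the route is rejoined.

Step 15 – incomplete or reversible seven-membered oxa-Michael ring closure (retro-addition, competing acetal formation with formaldehyde). Fallback: from 19, carry out only the hydrolysis and the methylenation and isolate the enal 21. Deprotonate both hydroxyl groups (KN(SiMe3)2, THF, −78 → 0 °C) so that conjugate addition of the endo alkoxide is driven to the aldehyde enolate, and trap with Ac2O as the enol acetate F5 (the primary alcohol is acetylated as well). i-Bu2AlH at −78 °C then reduces the tert-butyl ester to the aldehyde level and cleaves both acetyl groups, and on work-up the released C3 enolate closes on the C2 aldehyde to give lactol 25, where the route is rejoined (22–24 are bypassed).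

Further compounds
F1 | step 2 | mirror image of 4 (formed with 4 as the racemate) | OC(=O)[C@H]1[C@@H](C(=O)OC)[C@@H]2C=C[C@@]1(C)O2
F2 | step 2 | 1-phenylethylammonium salt of 4 (one amine enantiomer, its stereocentre left unspecified in the SMILES) | [O-]C(=O)[C@@H]1[C@H](C(=O)OC)[C@H]2C=C[C@]1(C)O2.CC([NH3+])c1ccccc1
F3 | step 13 | tert-butyl 8,8-dibromo-2-(2,2-dimethoxyethyl)-4-methyl-4-(triethylsilyloxy)bicyclo[5.1.0]octane-3-carboxylate | CC(C)(C)OC(=O)[C@@H]1[C@H](CC(OC)OC)[C@@H]2[C@@H](C2(Br)Br)CC[C@]1(C)O[Si](CC)(CC)CC
F4 | step 13 | 3-tert-butyl 8-methyl 8-bromo-2-(2,2-dimethoxyethyl)-4-methyl-4-(triethylsilyloxy)bicyclo[5.1.0]octane-3,8-dicarboxylate (epimers at the brominated carbon) | CC(C)(C)OC(=O)[C@@H]1[C@H](CC(OC)OC)[C@@H]2[C@@H](C2(Br)C(=O)OC)CC[C@]1(C)O[Si](CC)(CC)CC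
F5 | step 15 | enol acetate of 22 with C12–OAc (C3 enol acetate, C3=C4; tert-butyl ester and silyl ether kept) | CC(=O)OC[C@@]12COCC(=COC(C)=O)[C@@H]3[C@@H]1[C@@H]2CC[C@](C)(O[Si](CC)(CC)CC)[C@@H]3C(=O)OC(C)(C)C
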